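The numbers in the tables stem from a simulated flask with made-up constants.

- The epsilon run, with 6.7 mM of starting material, and the theta run, with 15 mM, each carried 1 mM of protic impurity. This is the limiting reagent of the quench, and it can claim up to 14.9% of the epsilon charge and 6.67% of the theta charge.

| flask | starting material | protic impurity | remark | time |
|---|---|---|---|---|
| epsilon | 6.7 mM | 1 mM | run made earlier |  |
| theta | 15 mM | 1 mM | run made earlier |  |
| flask | 10 mM | 1.00 mM |  | 15 h |

| run | time / h | intermediate C / % | product / % |
|---|---|---|---|
| epsilon | 0.250 | 14 | 0 |
| epsilon | 0.500 | 16 | 3 |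
| epsilon | 1.00 | 19 | 11 |
| epsilon | 2.00 | 14 | 17 |
| epsilon | 3.00 | 15 | 29 |
| epsilon | 6.00 | 9 | 48 |
| epsilon | 12.0 | 3 | 71 |
| theta | 0.250 | 12 | 2 |
| theta | 0.500 | 16 | 4 |
| theta | 1.00 | 16 | 8 |
| theta | 2.00 | 16 | 20 |
| theta | 3.00 | 16 | 28 |
| theta | 6.00 | 7 | 55 |
| theta | 12.0 | 3 | 74 |

(standard deviation of a reading: 2 percentage points)

- what may be going on: starting material -> intermediate A; starting material <-> intermediate B; intermediate A <-> intermediate C; intermediate A -> product; intermediate C <-> intermediate D; starting material + protic impurity -> quenched substrate

- time, not beyond 15 h, at which the flask holds most intermediate C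
- the amount of intermediate C, in percent of the starting material charged, at that time

- Between 0.500 h and 3.00 h, the readings of intermediate C average 16.0% in epsilon and 16.0% in theta.
- You carry forward the plateau fraction, which is that level divided by the part of the charge the impurity cannot claim, averaged over both runs: 18.0%.
- For the asked flask, this gives a level of 16.2%.
- The first readings of intermediate C in the two runs give a starting slope of 0.520 h⁻¹ as a fraction of the charge, so you reckon that the asked flask's curve reaches that level at a first knee near 0.311 h.
- The mean of the two runs' readings of intermediate C falls from 8.00% at 6.00 h to 3.00% at 12.0 h, which reads as a half-life of 4.24 h.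
- Traced back on a logarithmic scale, that fall meets the level at a second knee near 1.69 h. Traced forward, the same line gives an estimate of about 1.84% at 15 h.
- You therefore expect the top of the flask's curve midway between the knees, near 1.00 h.
- The forecast gave 16.5% at 1.4 h, later than the time reckoned here, and held that “the time is poorly defined, while the height is better defined”.
- The flask peaks at 1.05 h with 16.4% of intermediate C, and still holds 15.3% at 2.11 h. At the peak, 9.35% of the charge stands as quenched substrate, and the plateau fraction times the remainder gives 16.3%.

    starting material → intermediate A (k = 0.00110 s⁻¹)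
    starting material ⇌ intermediate B (K = 2.60, k = 0.00580 s⁻¹)
    intermediate A ⇌ intermediate C (K = 1.90, k = 0.0310 s⁻¹)
    intermediate A → product (k = 3.40 × 10⁻⁴ s⁻¹)
    intermediate C ⇌ intermediate D (K = 2.50, k = 8.80 × 10⁻⁴ s⁻¹)
    starting material + protic impurity → quenched substrate (k = 0.480 M⁻¹ s⁻¹)

- In the neighbouring flask with 4.0 mM of protic impurity, the plateau fraction, taking the whole of that impurity as claimed, gives an estimate of 10.8% of intermediate C at the top. The simulation gives 12.2% for that flask.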